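Chain atoms are numbered from the ethyl methyl (C1) to the benzylidene carbon (C14). Everything rests on cutting the C10–CH3 and C11–C12 bonds: in one flask the terminal C10≡C11 alkyne of a C1–C11 dienyne is methylaluminated and the alkenylalane so formed is allylated in SN2′ fashion on (E)-crotyl diethyl phosphate under CuCl2·2H2O and a chiral carbene ligand. The step exploits the E-trisubstituted C10=C11 alkene with its C10 methyl and the neighbouring bis-allylic C12 methyl stereocentre of the acyclic skipped C10–C14 diene; no ring is formed, the phenyl ring is bought. The precursor is the 3,7-bis-TBS ether of the (3R,6S,7R) dienyne; styrene cross-metathesis and desilylation finish.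

Key step: step 11

Assumption: the ligand antipode in step 11 is the one that directs the alkenyl group to the Si face of C3 of phosphate 18 (to be confirmed on a simple alkenylalane), and (E)-but-2-en-1-ol of high geometric purity is used, since Z isomer would erode the C12 ratio.

Configuration check: the target is 3R,6S,7R,12S with 4E,8E,10E,13E alkenes; the C6 methyl and C7 hydroxyl are syn. TBS = tert-butyldimethylsilyl.

Step 1
Reactants: 1 (E)-2-methylpent-2-enoic acid; 2 (4S)-4-isopropyl-1,3-oxazolidin-2-one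
Product: 4 (4S)-4-isopropyl-3-[(2E)-2-methylpent-2-enoyl]-1,3-oxazolidin-2-one, via mixed pivalic anhydride 3 (not isolated)
Conditions: t-BuCOCl, Et3N, THF, −20 °C; then LiCl, 2, −20 °C → rt
Reagents that add atoms: none
Why: N-acylation through a mixed anhydride, in which the hindered pivaloyl carbonyl steers the LiCl-activated oxazolidinone to the enoyl carbonyl and neither the stereocentre nor the alkene geometry is touched.

Step 2
Reactants: 4 (4S)-4-isopropyl-3-[(2E)-2-methylpent-2-enoyl]-1,3-oxazolidin-2-one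
Product: 6 (4S)-3-[(1E,3E)-1-[(tert-butyldimethylsilyl)oxy]-2-methylpenta-1,3-dien-1-yl]-4-isopropyl-1,3-oxazolidin-2-one, via sodium dienolate 5 (not isolated)
Conditions: NaN(SiMe3)2, THF, −78 °C; then TBSCl, −78 °C
Reagents that add atoms: tert-butyldimethylsilyl chloride, CC(C)(C)[Si](C)(C)Cl
Why: γ-Deprotonation of the enoyl imide and O-silylation (formation of a vinylketene silyl N,O-acetal), where deprotonation of the chelated s-trans imide should give the E,E dienyl geometry.

Step 3
Reactants: 7 3-(trimethylsilyl)propynal; 8 2-(triphenylphosphoranylidene)propanal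
Product: 9 (2E)-2-methyl-5-(trimethylsilyl)pent-2-en-4-ynal
Conditions: CH2Cl2, 0 °C → rt
Reagents that add atoms: none
Why: Wittig olefination with a stabilised formyl ylide, which should give the E enal (the future C8=C9 alkene) and stop after one homologation because the ynal is far more electrophilic than the product enal.

Step 4
Reactants: 9 (2E)-2-methyl-5-(trimethylsilyl)pent-2-en-4-ynal; 6 (4S)-3-[(1E,3E)-1-[(tert-butyldimethylsilyl)oxy]-2-methylpenta-1,3-dien-1-yl]-4-isopropyl-1,3-oxazolidin-2-one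
Product: 10 (4S)-3-[(2E,4S,5R,6E)-5-hydroxy-2,4,6-trimethyl-9-(trimethylsilyl)nona-2,6-dien-8-ynoyl]-4-isopropyl-1,3-oxazolidin-2-one
Conditions: TiCl4 (4 equiv), CH2Cl2, −78 → −40 °C
Reagents that add atoms: none
Why: Kobayashi vinylogous Mukaiyama aldol reaction run with excess TiCl4, the variant that turns α,β-unsaturated aldehydes toward the syn adduct: the γ-carbon of 6 attacks the Lewis-acid-bound aldehyde through an open transition state on the dienyl face away from the isopropyl group, which sets C6 (S), the excess TiCl4 reverses the usual anti preference so that C7 (R) forms syn to the C6 methyl, and the E C4=C5 alkene follows from the s-trans dienyl conformation.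

Step 5
Reactants: 10 (4S)-3-[(2E,4S,5R,6E)-5-hydroxy-2,4,6-trimethyl-9-(trimethylsilyl)nona-2,6-dien-8-ynoyl]-4-isopropyl-1,3-oxazolidin-2-one
Product: 11 (4S)-3-[(2E,4S,5R,6E)-5-[(tert-butyldimethylsilyl)oxy]-2,4,6-trimethyl-9-(trimethylsilyl)nona-2,6-dien-8-ynoyl]-4-isopropyl-1,3-oxazolidin-2-one
Conditions: TBSOTf, 2,6-lutidine, CH2Cl2, −78 → 0 °C
Reagents that add atoms: tert-butyldimethylsilyl trifluoromethanesulfonate, CC(C)(C)[Si](C)(C)OS(=O)(=O)C(F)(F)F
Why: Silyl ether formation at the hindered secondary allylic C7 alcohol with the reactive silyl triflate and a non-nucleophilic base, which leaves all stereocentres untouched.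

Step 6
Reactants: 11 (4S)-3-[(2E,4S,5R,6E)-5-[(tert-butyldimethylsilyl)oxy]-2,4,6-trimethyl-9-(trimethylsilyl)nona-2,6-dien-8-ynoyl]-4-isopropyl-1,3-oxazolidin-2-one
Product: 12 (2E,4S,5R,6E)-5-[(tert-butyldimethylsilyl)oxy]-2,4,6-trimethyl-9-(trimethylsilyl)nona-2,6-dien-8-ynal
Conditions: i-Bu2AlH, CH2Cl2, −78 °C; aq. potassium sodium tartrate
Reagents that add atoms: none
Why: Reductive cleavage of the N-acyl oxazolidinone, in which hydride addition gives a chelated aluminium hemiaminal that should persist at −78 °C and release the enal only on work-up, so that over-reduction is held back and auxiliary 2 is recovered.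

Step 7
Reactants: 12 (2E,4S,5R,6E)-5-[(tert-butyldimethylsilyl)oxy]-2,4,6-trimethyl-9-(trimethylsilyl)nona-2,6-dien-8-ynal; 13 diethylzinc
Product: 14 (3R,4E,6S,7R,8E)-7-[(tert-butyldimethylsilyl)oxy]-4,6,8-trimethyl-11-(trimethylsilyl)undeca-4,8-dien-10-yn-3-ol
Conditions: (+)-MIB [(2R)-3-exo-morpholinoisoborneol] (10 mol%), hexane/toluene, 0 °C
Reagents that add atoms: none
Why: Amino-alcohol-catalysed enantioselective 1,2-addition of a dialkylzinc to an aldehyde, in which the (+)-antipode of the catalyst should deliver ethyl to the Re face of the enal and set C3 (R) under catalyst control, the nearest existing centre (C6) lying three bonds away.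

Step 8
Reactants: 14 (3R,4E,6S,7R,8E)-7-[(tert-butyldimethylsilyl)oxy]-4,6,8-trimethyl-11-(trimethylsilyl)undeca-4,8-dien-10-yn-3-ol
Product: 15 (3E,5R,6S,7E,9R)-5,9-bis[(tert-butyldimethylsilyl)oxy]-4,6,8-trimethyl-1-(trimethylsilyl)undeca-3,7-dien-1-yne
Conditions: TBSOTf, 2,6-lutidine, CH2Cl2, −78 → 0 °C
Reagents that add atoms: tert-butyldimethylsilyl trifluoromethanesulfonate, CC(C)(C)[Si](C)(C)OS(=O)(=O)C(F)(F)F
Why: Silyl ether formation at the secondary allylic C3 alcohol under buffered conditions, which should avoid ionisation of the allylic position and keep C3 intact.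

Step 9
Reactants: 15 (3E,5R,6S,7E,9R)-5,9-bis[(tert-butyldimethylsilyl)oxy]-4,6,8-trimethyl-1-(trimethylsilyl)undeca-3,7-dien-1-yne
Product: 16 (3E,5R,6S,7E,9R)-5,9-bis[(tert-butyldimethylsilyl)oxy]-4,6,8-trimethylundeca-3,7-dien-1-yne
Conditions: K2CO3 (cat.), MeOH/THF, rt
Reagents that add atoms: none
Why: Base-catalysed methanolysis of the C(sp)–Si bond, which should spare the two oxygen-bound silyl ethers and free the terminal alkyne.

Step 10
Reactants: 17 (E)-but-2-en-1-ol
Product: 18 (E)-but-2-en-1-yl diethyl phosphate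
Conditions: (EtO)2P(O)Cl, Et3N, DMAP (cat.), CH2Cl2, 0 °C → rt
Reagents that add atoms: diethyl chlorophosphate, CCOP(=O)(Cl)OCC
Why: O-Phosphorylation of a primary allylic alcohol under basic conditions, which should proceed without allylic transposition and keep the E alkene.

Step 11
Reactants: 16 (3E,5R,6S,7E,9R)-5,9-bis[(tert-butyldimethylsilyl)oxy]-4,6,8-trimethylundeca-3,7-dien-1-yne; 19 trimethylaluminium; 18 (E)-but-2-en-1-yl diethyl phosphate
Product: 21 (3S,4E,6E,8R,9S,10E,12R)-8,12-bis[(tert-butyldimethylsilyl)oxy]-3,5,7,9,11-pentamethyltetradeca-1,4,6,10-tetraene, via dienyl(dimethyl)alane 20 (not isolated)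
Conditions: 19 (2.5 equiv), Cp2ZrCl2 (25 mol%), CH2Cl2, 0 °C → rt; volatiles removed in vacuo; then 18 (2 equiv), CuCl2·2H2O (5 mol%), chiral 4,5-diphenylimidazolinium salt bearing N-(2-sulfonatophenyl) and N-(2,6-diisopropylphenyl) groups (5 mol%, carbene released with Ag2O), THF, −15 °C
Reagents that add atoms: none
Why: Cp2ZrCl2 and Me3Al add methyl and aluminium in syn fashion across the terminal alkyne (Negishi carboalumination), methyl to the internal C10 and the metal to C11, so alane 20 carries the E C10=C11 geometry and the new C10–CH3 bond. The alkenyl group then passes from aluminium to copper and, held by the sulfonate-bearing carbene ligand, attacks C3 of phosphate 18 anti to the leaving group, after which reductive elimination forms C11–C12 at the branched position. The closest known reaction type is the carbene–copper-catalysed enantioselective allylic substitution of allylic phosphates with alkenylaluminium reagents, with the alane drawn here from a carboalumination; no ring is closed. The single new stereocentre C12 (S) is fixed by the chiral ligand, which directs the alkenyl group to the Si face of C3 of the E phosphate, while the existing centres (C7 is four bonds from C11) are too remote to compete. The step needs methyl delivery to C10 with syn addition, which the terminal alkyne and Cp2ZrCl2 secure, and SN2′ over SN2 attack as well as alkenyl over methyl transfer, which the copper–carbene catalyst with a phosphate leaving group secures. Because the medium is neither basic nor protic, the silyl ethers and trisubstituted alkenes should survive and C12 arises directly between its two alkenes without any enolisable intermediate.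

Step 12
Reactants: 21 (3S,4E,6E,8R,9S,10E,12R)-8,12-bis[(tert-butyldimethylsilyl)oxy]-3,5,7,9,11-pentamethyltetradeca-1,4,6,10-tetraene; 22 styrene
Product: 23 [(1E,3S,4E,6E,8R,9S,10E,12R)-8,12-bis[(tert-butyldimethylsilyl)oxy]-3,5,7,9,11-pentamethyltetradeca-1,4,6,10-tetraen-1-yl]benzene
Conditions: second-generation Grubbs catalyst (5 mol%), 22 (5 equiv), 1,4-benzoquinone (10 mol%), CH2Cl2, 40 °C
Reagents that add atoms: none
Why: Olefin cross-metathesis, in which only the monosubstituted C13=C14 vinyl group should engage the catalyst (the three trisubstituted alkenes are inert), styrene gives the E alkene, and the quinone suppresses hydride-mediated migration of the skipped diene so that C12 is not touched.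

Step 13
Reactants: 23 [(1E,3S,4E,6E,8R,9S,10E,12R)-8,12-bis[(tert-butyldimethylsilyl)oxy]-3,5,7,9,11-pentamethyltetradeca-1,4,6,10-tetraen-1-yl]benzene
Product: 24 (3R,4E,6S,7R,8E,10E,12S,13E)-4,6,8,10,12-pentamethyl-14-phenyltetradeca-4,8,10,13-tetraene-3,7-diol
Conditions: Bu4NF, THF, 0 °C → rt
Reagents that add atoms: none
Why: Fluoride-induced cleavage of both silyl ethers, driven by Si–F bond formation under non-acidic conditions that should avoid ionisation of the allylic C3 and C7 alcohols and leave every stereocentre and alkene as it is.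

Compound list
1 | (E)-2-methylpent-2-enoic acid | CC/C=C(\C)C(=O)O | starting material
2 | (4S)-4-isopropyl-1,3-oxazolidin-2-one | CC(C)[C@H]1COC(=O)N1 | starting material
3 | (E)-2-methylpent-2-enoic pivalic anhydride | CC/C=C(\C)C(=O)OC(=O)C(C)(C)C | intermediate
4 | (4S)-4-isopropyl-3-[(2E)-2-methylpent-2-enoyl]-1,3-oxazolidin-2-one | CC/C=C(\C)C(=O)N1C(=O)OC[C@@H]1C(C)C | intermediate
5 | sodium (1E,3E)-2-methyl-1-[(4S)-4-isopropyl-2-oxo-1,3-oxazolidin-3-yl]penta-1,3-dien-1-olate | C/C=C/C(C)=C(/[O-])N1C(=O)OC[C@@H]1C(C)C.[Na+] | intermediate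
6 | (4S)-3-[(1E,3E)-1-[(tert-butyldimethylsilyl)oxy]-2-methylpenta-1,3-dien-1-yl]-4-isopropyl-1,3-oxazolidin-2-one | C/C=C/C(C)=C(/O[Si](C)(C)C(C)(C)C)N1C(=O)OC[C@@H]1C(C)C | intermediate
7 | 3-(trimethylsilyl)propynal | C[Si](C)(C)C#CC=O | starting material
8 | 2-(triphenylphosphoranylidene)propanal | CC(C=O)=P(c1ccccc1)(c1ccccc1)c1ccccc1 | starting material
9 | (2E)-2-methyl-5-(trimethylsilyl)pent-2-en-4-ynal | O=C/C(C)=C/C#C[Si](C)(C)C | intermediate
10 | (4S)-3-[(2E,4S,5R,6E)-5-hydroxy-2,4,6-trimethyl-9-(trimethylsilyl)nona-2,6-dien-8-ynoyl]-4-isopropyl-1,3-oxazolidin-2-one | CC(C)[C@H]1COC(=O)N1C(=O)/C(C)=C/[C@H](C)[C@@H](O)/C(C)=C/C#C[Si](C)(C)C | intermediate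
11 | (4S)-3-[(2E,4S,5R,6E)-5-[(tert-butyldimethylsilyl)oxy]-2,4,6-trimethyl-9-(trimethylsilyl)nona-2,6-dien-8-ynoyl]-4-isopropyl-1,3-oxazolidin-2-one | CC(C)[C@H]1COC(=O)N1C(=O)/C(C)=C/[C@H](C)[C@@H](O[Si](C)(C)C(C)(C)C)/C(C)=C/C#C[Si](C)(C)C | intermediate
12 | (2E,4S,5R,6E)-5-[(tert-butyldimethylsilyl)oxy]-2,4,6-trimethyl-9-(trimethylsilyl)nona-2,6-dien-8-ynal | O=C/C(C)=C/[C@H](C)[C@@H](O[Si](C)(C)C(C)(C)C)/C(C)=C/C#C[Si](C)(C)C | intermediate
13 | diethylzinc | CC[Zn]CC | starting material
14 | (3R,4E,6S,7R,8E)-7-[(tert-butyldimethylsilyl)oxy]-4,6,8-trimethyl-11-(trimethylsilyl)undeca-4,8-dien-10-yn-3-ol | CC[C@@H](O)/C(C)=C/[C@H](C)[C@@H](O[Si](C)(C)C(C)(C)C)/C(C)=C/C#C[Si](C)(C)C | intermediate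
15 | (3E,5R,6S,7E,9R)-5,9-bis[(tert-butyldimethylsilyl)oxy]-4,6,8-trimethyl-1-(trimethylsilyl)undeca-3,7-dien-1-yne | CC[C@@H](O[Si](C)(C)C(C)(C)C)/C(C)=C/[C@H](C)[C@@H](O[Si](C)(C)C(C)(C)C)/C(C)=C/C#C[Si](C)(C)C | intermediate
16 | (3E,5R,6S,7E,9R)-5,9-bis[(tert-butyldimethylsilyl)oxy]-4,6,8-trimethylundeca-3,7-dien-1-yne | CC[C@@H](O[Si](C)(C)C(C)(C)C)/C(C)=C/[C@H](C)[C@@H](O[Si](C)(C)C(C)(C)C)/C(C)=C/C#C | intermediate
17 | (E)-but-2-en-1-ol | C/C=C/CO | starting material
18 | (E)-but-2-en-1-yl diethyl phosphate | C/C=C/COP(=O)(OCC)OCC | intermediate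
19 | trimethylaluminium | C[Al](C)C | starting material
20 | [(1E,3E,5R,6S,7E,9R)-5,9-bis[(tert-butyldimethylsilyl)oxy]-2,4,6,8-tetramethylundeca-1,3,7-trien-1-yl]dimethylalumane | CC[C@@H](O[Si](C)(C)C(C)(C)C)/C(C)=C/[C@H](C)[C@@H](O[Si](C)(C)C(C)(C)C)/C(C)=C/C(C)=C/[Al](C)C | intermediate
21 | (3S,4E,6E,8R,9S,10E,12R)-8,12-bis[(tert-butyldimethylsilyl)oxy]-3,5,7,9,11-pentamethyltetradeca-1,4,6,10-tetraene | CC[C@@H](O[Si](C)(C)C(C)(C)C)/C(C)=C/[C@H](C)[C@@H](O[Si](C)(C)C(C)(C)C)/C(C)=C/C(C)=C/[C@@H](C)C=C | intermediate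
22 | styrene | C=Cc1ccccc1 | starting material
23 | [(1E,3S,4E,6E,8R,9S,10E,12R)-8,12-bis[(tert-butyldimethylsilyl)oxy]-3,5,7,9,11-pentamethyltetradeca-1,4,6,10-tetraen-1-yl]benzene | CC[C@@H](O[Si](C)(C)C(C)(C)C)/C(C)=C/[C@H](C)[C@@H](O[Si](C)(C)C(C)(C)C)/C(C)=C/C(C)=C/[C@@H](C)/C=C/c1ccccc1 | intermediate
24 | (3R,4E,6S,7R,8E,10E,12S,13E)-4,6,8,10,12-pentamethyl-14-phenyltetradeca-4,8,10,13-tetraene-3,7-diol | CC[C@@H](O)/C(C)=C/[C@H](C)[C@@H](O)/C(C)=C/C(C)=C/[C@@H](C)/C=C/c1ccccc1 | target

Total step count: 13.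
Longest linear sequence: 11 steps (steps 1, 2, 4–9, 11–13, counted from acid 1).

Steps most likely to fail

1. Step 11. The copper stage may suffer from methyl competing with alkenyl transfer, from residual aluminium and zirconium Lewis acids eroding the branched and facial selectivity, or from ionisation of the C7 silyl ether in the one-pot mixture. The fallback separates the two events. Setting out from 16, the same methylalumination gives alane 20, which is quenched with 2-methoxy-4,4,5,5-tetramethyl-1,3,2-dioxaborolane to give the isolable dienylboronate 2-[(1E,3E,5R,6S,7E,9R)-5,9-bis[(tert-butyldimethylsilyl)oxy]-2,4,6,8-tetramethylundeca-1,3,7-trien-1-yl]-4,4,5,5-tetramethyl-1,3,2-dioxaborolane F1. After chromatography, F1 is coupled with phosphate 18 by the known copper–carbene-catalysed enantioselective allylic substitution with alkenylboronates (CuCl, the same class of chiral imidazolinium salt, NaOMe, THF), which comes back to the route at 21.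

2. Step 4. The syn preference or the conversion of the vinylogous aldol may be poor with this conjugated enynal, giving a mixture at C7. The fallback builds the C6–C7 syn pair by an Evans boron aldol. Setting out from 9, reaction with commercial (4R)-4-benzyl-3-propanoyl-1,3-oxazolidin-2-one (Bu2BOTf, i-Pr2NEt, CH2Cl2, −78 → 0 °C) should give, through the Zimmerman–Traxler chair of the Z boron enolate, the syn adduct (4R)-4-benzyl-3-[(2R,3R,4E)-3-hydroxy-2,4-dimethyl-7-(trimethylsilyl)hept-4-en-6-ynoyl]-1,3-oxazolidin-2-one F2. Transamidation (MeONHMe·HCl, Me3Al) gives the Weinreb amide (2R,3R,4E)-3-hydroxy-N-methoxy-N,2,4-trimethyl-7-(trimethylsilyl)hept-4-en-6-ynamide F3, and silylation (TBSOTf, 2,6-lutidine) gives (2R,3R,4E)-3-[(tert-butyldimethylsilyl)oxy]-N-methoxy-N,2,4-trimethyl-7-(trimethylsilyl)hept-4-en-6-ynamide F4. Reduction with i-Bu2AlH gives the aldehyde (2R,3R,4E)-3-[(tert-butyldimethylsilyl)oxy]-2,4-dimethyl-7-(trimethylsilyl)hept-4-en-6-ynal F5. A Wittig reaction of F5 with ylide 8 (toluene, 90 °C) installs the E C4=C5 enal and comes back to the route at 12.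

3. Step 12. The metathesis catalyst may be slowed by the C12 branch next to the vinyl group, or may move the skipped diene into conjugation and so endanger C12. The fallback forms the styryl unit by C–C coupling at C14 instead of metathesis. Setting out from 21, a Mizoroki–Heck arylation with iodobenzene under ligand-free phase-transfer conditions (Pd(OAc)2, Bu4NCl, NaHCO3, DMF, 50 °C) should arylate the terminal carbon of the only monosubstituted alkene, and β-hydride elimination toward the benzylic position gives the E styrene, which comes back to the route at 23 without any new compound on the way.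

Further compounds
F1 | step 11 | 2-[(1E,3E,5R,6S,7E,9R)-5,9-bis[(tert-butyldimethylsilyl)oxy]-2,4,6,8-tetramethylundeca-1,3,7-trien-1-yl]-4,4,5,5-tetramethyl-1,3,2-dioxaborolane | CC[C@@H](O[Si](C)(C)C(C)(C)C)/C(C)=C/[C@H](C)[C@@H](O[Si](C)(C)C(C)(C)C)/C(C)=C/C(C)=C/B1OC(C)(C)C(C)(C)O1
F2 | step 4 | (4R)-4-benzyl-3-[(2R,3R,4E)-3-hydroxy-2,4-dimethyl-7-(trimethylsilyl)hept-4-en-6-ynoyl]-1,3-oxazolidin-2-one | O=C(N1C(=O)OC[C@H]1Cc1ccccc1)[C@H](C)[C@@H](O)/C(C)=C/C#C[Si](C)(C)C
F3 | step 4 | (2R,3R,4E)-3-hydroxy-N-methoxy-N,2,4-trimethyl-7-(trimethylsilyl)hept-4-en-6-ynamide | CON(C)C(=O)[C@H](C)[C@@H](O)/C(C)=C/C#C[Si](C)(C)C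
F4 | step 4 | (2R,3R,4E)-3-[(tert-butyldimethylsilyl)oxy]-N-methoxy-N,2,4-trimethyl-7-(trimethylsilyl)hept-4-en-6-ynamide | CON(C)C(=O)[C@H](C)[C@@H](O[Si](C)(C)C(C)(C)C)/C(C)=C/C#C[Si](C)(C)C
F5 | step 4 | (2R,3R,4E)-3-[(tert-butyldimethylsilyl)oxy]-2,4-dimethyl-7-(trimethylsilyl)hept-4-en-6-ynal | O=C[C@H](C)[C@@H](O[Si](C)(C)C(C)(C)C)/C(C)=C/C#C[Si](C)(C)C
F0 | step 12 | none | none
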